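**Retrosynthetic overview**
1. Vinyl carbinol of 23 ⇐ reductive opening of epoxy iodide 22 ⇐ Sharpless epoxidation of E-allylic alcohol 20 ⇐ methylalumination/formaldehyde capture of alkyne 18.
2. 18 ⇐ bromo δ-lactone 15 (DIBAL, then Ohira–Bestmann). The C–Br bond ⇐ SN2 inversion of axial alcohol 14 while the ring tertiary OH is locked in the lactone.
3. Lactone 13 ⇐ keto ester 11 + MeMgBr (equatorial attack, then lactonisation).
4. Key bond, ring C-2–CH2 ⇐ Mukaiyama–Michael addition of enol silane 9 to methyl acrylate 10. 9 ⇐ Me2CuLi/TMSCl on enone 8.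
5. 8 ⇐ Stork–Danheiser sequence on resolved 6-oxygenated 3-ethoxycyclohexenone. Ring order: the carbocycle is bought with 1; the δ-lactone ring forms in step 7 and opens in steps 10–11; the oxirane forms in step 13 and opens in step 15.

Assumption: the lipase hydrolyses the (R)-acetate of 2 faster (Kazlauskas rule); if a batch shows the opposite preference, the recovered acetate is methanolysed to the same alcohol 3.
Ring numbering in the comments: C-1 = carbonyl/carbinol carbon, C-2 = side-chain carbon, C-3 = quaternary carbon, C-4 = O/Br-bearing carbon.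

**Step 1**
Reactants: 1 3-ethoxycyclohex-2-en-1-one
Product: 2 rac-6-acetoxy-3-ethoxycyclohex-2-en-1-one
Conditions: Mn(OAc)3 (3 equiv), benzene, reflux, Dean–Stark, 12 h
Reagents that add atoms: manganese triacetate, CC(=O)[O-].CC(=O)[O-].CC(=O)[O-].[Mn+3]
Why: Manganese triacetate α′-acetoxylation oxidises the cross-conjugated enol of the vinylogous ester only at C-6 and gives the racemic acetate.

**Step 2**
Reactants: 2 rac-6-acetoxy-3-ethoxycyclohex-2-en-1-one
Product: 3 (6R)-3-ethoxy-6-hydroxycyclohex-2-en-1-one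
Conditions: Burkholderia cepacia lipase (lipase PS), pH 7 phosphate buffer/DMSO, rt, stopped at about 45% conversion, chromatography
Reagents that add atoms: none
Why: In this enzymatic kinetic resolution by ester hydrolysis the (R)-acetate (carbonyl side large, CH2 side medium) is cleaved faster, so (R)-3 is obtained in high ee, the unreacted enantiomer of 2 is separated, and the carbinol centre that steers all later ring stereocentres is set.

**Step 3**
Reactants: 3 (6R)-3-ethoxy-6-hydroxycyclohex-2-en-1-one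
Product: 4 (6R)-6-(tert-butyldimethylsilyloxy)-3-ethoxycyclohex-2-en-1-one
Conditions: TBSCl, imidazole, DMF, 0 °C → rt
Reagents that add atoms: TBSCl, CC(C)(C)[Si](C)(C)Cl
Why: Standard silyl ether protection under mild base leaves the α-oxygenated centre untouched and installs a bulky, Lewis-acid-tolerant directing group.

**Step 4**
Reactants: 4 (6R)-6-(tert-butyldimethylsilyloxy)-3-ethoxycyclohex-2-en-1-one; 5 5-bromo-2-methylpent-2-ene
Product: 8 (4R)-4-(tert-butyldimethylsilyloxy)-3-(4-methylpent-3-en-1-yl)cyclohex-2-en-1-one, via homoprenylmagnesium bromide 6 (not isolated), via tertiary allylic carbinol 7 (not isolated)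
Conditions: 5, Mg, THF, rt; then 4, LaCl3·2LiCl (0.3 equiv), 0 °C → rt; then 1 M HCl, THF, 0 °C, 30 min
Reagents that add atoms: none
Why: In this Stork–Danheiser enone transposition, 1,2-addition of the Grignard reagent to the vinylogous ester is followed by acid hydrolysis and dehydration that moves the carbonyl, and the silyloxy stereocentre takes no part.

**Step 5**
Reactants: 8 (4R)-4-(tert-butyldimethylsilyloxy)-3-(4-methylpent-3-en-1-yl)cyclohex-2-en-1-one
Product: 9 (3S,4R)-4-(tert-butyldimethylsilyloxy)-3-methyl-3-(4-methylpent-3-en-1-yl)-1-(trimethylsilyloxy)cyclohex-1-ene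
Conditions: MeLi (4 equiv), CuBr·SMe2 (2 equiv), Et2O, 0 °C; then TMSCl (4 equiv), 8, THF, −78 → −30 °C; Et3N, cold aq. NaHCO3
Reagents that add atoms: MeLi (delivered as Me2CuLi), [Li]C; TMSCl, C[Si](C)(C)Cl
Why: In this TMSCl-accelerated Gilman conjugate addition, A(1,2) strain with the C-3 chain makes the C-4 silyloxy group pseudoaxial, so methyl enters axially from the opposite face, setting quaternary C-3 as (S), and the enolate is trapped regiospecifically towards C-2.

**Step 6 (key step)**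
Reactants: 9 (3S,4R)-4-(tert-butyldimethylsilyloxy)-3-methyl-3-(4-methylpent-3-en-1-yl)-1-(trimethylsilyloxy)cyclohex-1-ene; 10 methyl acrylate
Product: 11 methyl 3-[(1S,2S,3R)-3-(tert-butyldimethylsilyloxy)-2-methyl-2-(4-methylpent-3-en-1-yl)-6-oxocyclohexyl]propanoate
Conditions: 10 (3 equiv), TiCl4 (1.1 equiv), CH2Cl2, −78 °C, 2 h; cold aq. NaHCO3
Reagents that add atoms: none
Why: In this intermolecular Mukaiyama–Michael addition the TiCl4-activated acrylate is attacked by C-2 of the regiodefined enol silane on the face anti to the axial homoprenyl chain and to the C-4 silyloxy group (cis to the small methyl), which sets C-2 kinetically, and the cold buffered work-up prevents epimerisation.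

**Step 7**
Reactants: 11 methyl 3-[(1S,2S,3R)-3-(tert-butyldimethylsilyloxy)-2-methyl-2-(4-methylpent-3-en-1-yl)-6-oxocyclohexyl]propanoate
Product: 13 (4aS,5S,6R,8aR)-6-(tert-butyldimethylsilyloxy)-5,8a-dimethyl-5-(4-methylpent-3-en-1-yl)octahydro-2H-chromen-2-one, via hydroxy ester 12 (not isolated)
Conditions: MeMgBr (1.3 equiv), LaCl3·2LiCl (1 equiv), THF, −78 → −40 °C; AcOH quench; then PPTS (cat.), toluene, 60 °C
Reagents that add atoms: MeMgBr, C[Mg]Br
Why: In this lanthanide-promoted, non-enolising Grignard 1,2-addition the ketone reacts before the ester; the axial face is blocked by the axial C-3 methyl, so methyl enters equatorially, and the resulting axial OH is cis to the side chain and closes to the δ-lactone, which masks the tertiary alcohol.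

**Step 8**
Reactants: 13 (4aS,5S,6R,8aR)-6-(tert-butyldimethylsilyloxy)-5,8a-dimethyl-5-(4-methylpent-3-en-1-yl)octahydro-2H-chromen-2-one
Product: 14 (4aS,5S,6R,8aR)-6-hydroxy-5,8a-dimethyl-5-(4-methylpent-3-en-1-yl)octahydro-2H-chromen-2-one
Conditions: HF·pyridine, pyridine, THF, 0 °C → rt
Reagents that add atoms: none
Why: Buffered fluoride desilylation frees the axial C-4 alcohol without touching the lactone, the alkene or any stereocentre.

**Step 9**
Reactants: 14 (4aS,5S,6R,8aR)-6-hydroxy-5,8a-dimethyl-5-(4-methylpent-3-en-1-yl)octahydro-2H-chromen-2-one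
Product: 15 (4aS,5S,6S,8aR)-6-bromo-5,8a-dimethyl-5-(4-methylpent-3-en-1-yl)octahydro-2H-chromen-2-one
Conditions: CBr4 (3 equiv), P(n-C8H17)3 (3 equiv), 1-methylcyclohexene (5 equiv), toluene, 0 → 70 °C
Reagents that add atoms: CBr4, BrC(Br)(Br)Br
Why: In this Appel-type SN2 displacement bromide expels the axial oxyphosphonium group from the rear, turning the (R) axial alcohol into the (S) equatorial bromide; the nucleophilic trialkylphosphine and the HBr-trapping alkene are chosen for the neopentylic site, and the tertiary oxygen is safe as the lactone.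

**Step 10**
Reactants: 15 (4aS,5S,6S,8aR)-6-bromo-5,8a-dimethyl-5-(4-methylpent-3-en-1-yl)octahydro-2H-chromen-2-one
Product: 16 (4aS,5S,6S,8aR)-6-bromo-5,8a-dimethyl-5-(4-methylpent-3-en-1-yl)octahydro-2H-chromen-2-ol (anomers)
Conditions: i-Bu2AlH (1.1 equiv), CH2Cl2, −78 °C; Rochelle salt
Reagents that add atoms: none
Why: Partial lactone reduction stops at the stable tetrahedral aluminate at −78 °C, the equatorial neopentylic bromide is inert to the hydride, and the anomeric centre is of no consequence.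

**Step 11**
Reactants: 16 (4aS,5S,6S,8aR)-6-bromo-5,8a-dimethyl-5-(4-methylpent-3-en-1-yl)octahydro-2H-chromen-2-ol
Product: 18 (1R,2S,3S,4S)-4-bromo-2-(but-3-yn-1-yl)-1,3-dimethyl-3-(4-methylpent-3-en-1-yl)cyclohexan-1-ol, via open-chain hydroxy aldehyde 17 (not isolated)
Conditions: dimethyl (1-diazo-2-oxopropyl)phosphonate (2 equiv), K2CO3 (3 equiv), MeOH, rt
Reagents that add atoms: Ohira–Bestmann reagent, COP(=O)(OC)C(=[N+]=[N-])C(C)=O
Why: In this Ohira–Bestmann (Seyferth–Gilbert) homologation the lactol reacts through its aldehyde tautomer under carbonate conditions that leave the bromide and all stereocentres alone.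

**Step 12**
Reactants: 18 (1R,2S,3S,4S)-4-bromo-2-(but-3-yn-1-yl)-1,3-dimethyl-3-(4-methylpent-3-en-1-yl)cyclohexan-1-ol
Product: 20 (1R,2S,3S,4S)-4-bromo-2-[(3E)-5-hydroxy-3-methylpent-3-en-1-yl]-1,3-dimethyl-3-(4-methylpent-3-en-1-yl)cyclohexan-1-ol, via alkenylalane 19 (not isolated)
Conditions: AlMe3 (4 equiv), Cp2ZrCl2 (0.3 equiv), CH2Cl2, 0 °C → rt; concentrate; n-BuLi, THF, −78 °C; (CH2O)n, → rt; aq. work-up
Reagents that add atoms: AlMe3, C[Al](C)C; paraformaldehyde (as formaldehyde), C=O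
Why: Negishi zirconium-catalysed methylalumination adds Me and Al syn with Me on the internal carbon, and C–Al to C–CH2OH exchange with retention gives only the E-trisubstituted allylic alcohol, while the extra AlMe3 merely caps the tertiary OH as its alkoxide.

**Step 13**
Reactants: 20 (1R,2S,3S,4S)-4-bromo-2-[(3E)-5-hydroxy-3-methylpent-3-en-1-yl]-1,3-dimethyl-3-(4-methylpent-3-en-1-yl)cyclohexan-1-ol
Product: 21 (1R,2S,3S,4S)-4-bromo-2-{2-[(2S,3S)-3-(hydroxymethyl)-2-methyloxiran-2-yl]ethyl}-1,3-dimethyl-3-(4-methylpent-3-en-1-yl)cyclohexan-1-ol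
Conditions: Ti(OiPr)4 (0.2 equiv), L-(+)-diethyl tartrate (0.24 equiv), t-BuOOH (2 equiv), 4 Å MS, CH2Cl2, −20 °C
Reagents that add atoms: t-BuOOH, CC(C)(C)OO
Why: In this Katsuki–Sharpless asymmetric epoxidation the L-(+)-tartrate catalyst delivers oxygen to the same face as with geraniol and gives the (2S,3S)-epoxide under reagent control, while the isolated trisubstituted alkene is not epoxidised.

**Step 14**
Reactants: 21 (1R,2S,3S,4S)-4-bromo-2-{2-[(2S,3S)-3-(hydroxymethyl)-2-methyloxiran-2-yl]ethyl}-1,3-dimethyl-3-(4-methylpent-3-en-1-yl)cyclohexan-1-ol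
Product: 22 (1R,2S,3S,4S)-4-bromo-2-{2-[(2S,3R)-3-(iodomethyl)-2-methyloxiran-2-yl]ethyl}-1,3-dimethyl-3-(4-methylpent-3-en-1-yl)cyclohexan-1-ol
Conditions: I2, PPh3, imidazole, THF, 0 °C, 20 min
Reagents that add atoms: iodine, II
Why: Garegg–Samuelsson (Appel-type) iodination reacts only at the unhindered primary alcohol, the hindered tertiary OH is inert, and the descriptor at the oxirane CH changes by priority only.

**Step 15**
Reactants: 22 (1R,2S,3S,4S)-4-bromo-2-{2-[(2S,3R)-3-(iodomethyl)-2-methyloxiran-2-yl]ethyl}-1,3-dimethyl-3-(4-methylpent-3-en-1-yl)cyclohexan-1-ol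
Product: 23 (1R,2S,3S,4S)-4-bromo-2-[(3S)-3-hydroxy-3-methylpent-4-en-1-yl]-1,3-dimethyl-3-(4-methylpent-3-en-1-yl)cyclohexan-1-ol (target)
Conditions: activated Zn dust, AcOH (3 equiv), EtOH, rt
Reagents that add atoms: none
Why: In this zinc-mediated reductive β-elimination of the β-iodo epoxide the CH–O bond breaks to form the vinyl group while the C(Me)–O bond stays intact, so the (S) tertiary carbinol is retained and the unactivated secondary bromide is not reduced.

**Compound list**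
1 | 3-ethoxycyclohex-2-en-1-one | CCOC1=CC(=O)CCC1 | starting material
2 | rac-6-acetoxy-3-ethoxycyclohex-2-en-1-one | CCOC1=CC(=O)C(OC(C)=O)CC1 | intermediate
3 | (6R)-3-ethoxy-6-hydroxycyclohex-2-en-1-one | CCOC1=CC(=O)[C@H](O)CC1 | intermediate
4 | (6R)-6-(tert-butyldimethylsilyloxy)-3-ethoxycyclohex-2-en-1-one | CCOC1=CC(=O)[C@H](O[Si](C)(C)C(C)(C)C)CC1 | intermediate
5 | 5-bromo-2-methylpent-2-ene | CC(C)=CCCBr | starting material
6 | (4-methylpent-3-en-1-yl)magnesium bromide | CC(C)=CCC[Mg]Br | intermediate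
7 | (6R)-6-(tert-butyldimethylsilyloxy)-3-ethoxy-1-(4-methylpent-3-en-1-yl)cyclohex-2-en-1-ol (C-1 epimers) | CCOC1=CC(O)(CCC=C(C)C)[C@H](O[Si](C)(C)C(C)(C)C)CC1 | intermediate
8 | (4R)-4-(tert-butyldimethylsilyloxy)-3-(4-methylpent-3-en-1-yl)cyclohex-2-en-1-one | O=C1C=C(CCC=C(C)C)[C@H](O[Si](C)(C)C(C)(C)C)CC1 | intermediate
9 | (3S,4R)-4-(tert-butyldimethylsilyloxy)-3-methyl-3-(4-methylpent-3-en-1-yl)-1-(trimethylsilyloxy)cyclohex-1-ene | C[Si](C)(C)OC1=C[C@](C)(CCC=C(C)C)[C@H](O[Si](C)(C)C(C)(C)C)CC1 | intermediate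
10 | methyl acrylate | C=CC(=O)OC | starting material
11 | methyl 3-[(1S,2S,3R)-3-(tert-butyldimethylsilyloxy)-2-methyl-2-(4-methylpent-3-en-1-yl)-6-oxocyclohexyl]propanoate | COC(=O)CC[C@H]1[C@](C)(CCC=C(C)C)[C@H](O[Si](C)(C)C(C)(C)C)CCC1=O | intermediate
12 | methyl 3-[(1S,2S,3R,6R)-3-(tert-butyldimethylsilyloxy)-6-hydroxy-2,6-dimethyl-2-(4-methylpent-3-en-1-yl)cyclohexyl]propanoate | COC(=O)CC[C@H]1[C@](C)(CCC=C(C)C)[C@H](O[Si](C)(C)C(C)(C)C)CC[C@@]1(C)O | intermediate
13 | (4aS,5S,6R,8aR)-6-(tert-butyldimethylsilyloxy)-5,8a-dimethyl-5-(4-methylpent-3-en-1-yl)octahydro-2H-chromen-2-one | O=C1CC[C@H]2[C@](C)(CCC=C(C)C)[C@H](O[Si](C)(C)C(C)(C)C)CC[C@@]2(C)O1 | intermediate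
14 | (4aS,5S,6R,8aR)-6-hydroxy-5,8a-dimethyl-5-(4-methylpent-3-en-1-yl)octahydro-2H-chromen-2-one | O=C1CC[C@H]2[C@](C)(CCC=C(C)C)[C@H](O)CC[C@@]2(C)O1 | intermediate
15 | (4aS,5S,6S,8aR)-6-bromo-5,8a-dimethyl-5-(4-methylpent-3-en-1-yl)octahydro-2H-chromen-2-one | O=C1CC[C@H]2[C@](C)(CCC=C(C)C)[C@@H](Br)CC[C@@]2(C)O1 | intermediate
16 | (4aS,5S,6S,8aR)-6-bromo-5,8a-dimethyl-5-(4-methylpent-3-en-1-yl)octahydro-2H-chromen-2-ol (anomers) | OC1CC[C@H]2[C@](C)(CCC=C(C)C)[C@@H](Br)CC[C@@]2(C)O1 | intermediate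
17 | 3-[(1S,2S,3S,6R)-3-bromo-6-hydroxy-2,6-dimethyl-2-(4-methylpent-3-en-1-yl)cyclohexyl]propanal | O=CCC[C@H]1[C@](C)(CCC=C(C)C)[C@@H](Br)CC[C@@]1(C)O | intermediate
18 | (1R,2S,3S,4S)-4-bromo-2-(but-3-yn-1-yl)-1,3-dimethyl-3-(4-methylpent-3-en-1-yl)cyclohexan-1-ol | C#CCC[C@H]1[C@](C)(CCC=C(C)C)[C@@H](Br)CC[C@@]1(C)O | intermediate
19 | (E)-alkenyl(dimethyl)alane of 18, tertiary OH as its dimethylaluminium alkoxide | C[Al](C)/C=C(\C)CC[C@H]1[C@](C)(CCC=C(C)C)[C@@H](Br)CC[C@@]1(C)O[Al](C)C | intermediate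
20 | (1R,2S,3S,4S)-4-bromo-2-[(3E)-5-hydroxy-3-methylpent-3-en-1-yl]-1,3-dimethyl-3-(4-methylpent-3-en-1-yl)cyclohexan-1-ol | OC/C=C(\C)CC[C@H]1[C@](C)(CCC=C(C)C)[C@@H](Br)CC[C@@]1(C)O | intermediate
21 | (1R,2S,3S,4S)-4-bromo-2-{2-[(2S,3S)-3-(hydroxymethyl)-2-methyloxiran-2-yl]ethyl}-1,3-dimethyl-3-(4-methylpent-3-en-1-yl)cyclohexan-1-ol | OC[C@@H]1O[C@@]1(C)CC[C@H]2[C@](C)(CCC=C(C)C)[C@@H](Br)CC[C@@]2(C)O | intermediate
22 | (1R,2S,3S,4S)-4-bromo-2-{2-[(2S,3R)-3-(iodomethyl)-2-methyloxiran-2-yl]ethyl}-1,3-dimethyl-3-(4-methylpent-3-en-1-yl)cyclohexan-1-ol | IC[C@@H]1O[C@@]1(C)CC[C@H]2[C@](C)(CCC=C(C)C)[C@@H](Br)CC[C@@]2(C)O | intermediate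
23 | (1R,2S,3S,4S)-4-bromo-2-[(3S)-3-hydroxy-3-methylpent-4-en-1-yl]-1,3-dimethyl-3-(4-methylpent-3-en-1-yl)cyclohexan-1-ol | C=C[C@@](C)(O)CC[C@H]1[C@](C)(CCC=C(C)C)[C@@H](Br)CC[C@@]1(C)O | target

**Totals:** 15 steps; longest linear sequence 15 steps (from 1).

**Three steps most likely to fail**

Step 6. The nucleophilic carbon is neopentylic and acrylate is a weak acceptor, so protodesilylation, cyclobutane formation or partial C-2 epimerisation may dominate.
- The fallback sets out from 9. MeLi cleaves it to the lithium enolate, which is alkylated with allyl iodide (THF/DMPU, −78 → 0 °C, same facial bias) to give allyl ketone F1.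
- MeMgBr/LaCl3·2LiCl then adds from the equatorial side to give tertiary carbinol F2.
- 9-BBN hydroborates only the terminal alkene, and NaBO3 oxidation gives diol F3.
- TEMPO/PhI(OAc)2 oxidative lactonisation brings the material back to the route at 13.

Step 9. Backside attack at the neopentylic carbon is eclipsed by the axial methyl, so E2 to the ring alkene or a methyl shift can compete.
- The fallback sets out from 14 and separates activation from substitution.
- ClCH2SO2Cl/pyridine at 0 °C gives the isolable chloromethanesulfonate F4.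
- F4 is displaced with dry LiBr in DMF/toluene at 40–60 °C, in the absence of any phosphorus base, with the same inversion.
- This returns to the route at 15.

Step 12. The Lewis-acidic Al/Zr medium could ionise the secondary bromide or the tertiary alkoxide.
- The fallback sets out from 18. Double deprotonation (EtMgBr, 2.2 equiv) and paraformaldehyde give propargylic alcohol F5.
- Hydroxyl-directed trans-hydroalumination with NaAlH2(OCH2CH2OMe)2 followed by I2 gives (Z)-iodoalkenol F6.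
- Methyl coupling with Me2CuLi (0 °C, retention of geometry) returns to the route at 20.

**Further compounds**
F1 | step 6 | (2S,3S,4R)-4-(tert-butyldimethylsilyloxy)-3-methyl-3-(4-methylpent-3-en-1-yl)-2-(prop-2-en-1-yl)cyclohexan-1-one | C=CC[C@H]1[C@](C)(CCC=C(C)C)[C@H](O[Si](C)(C)C(C)(C)C)CCC1=O
F2 | step 6 | (1R,2S,3S,4R)-4-(tert-butyldimethylsilyloxy)-1,3-dimethyl-3-(4-methylpent-3-en-1-yl)-2-(prop-2-en-1-yl)cyclohexan-1-ol | C=CC[C@H]1[C@](C)(CCC=C(C)C)[C@H](O[Si](C)(C)C(C)(C)C)CC[C@@]1(C)O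
F3 | step 6 | (1R,2S,3S,4R)-4-(tert-butyldimethylsilyloxy)-2-(3-hydroxypropyl)-1,3-dimethyl-3-(4-methylpent-3-en-1-yl)cyclohexan-1-ol | OCCC[C@H]1[C@](C)(CCC=C(C)C)[C@H](O[Si](C)(C)C(C)(C)C)CC[C@@]1(C)O
F4 | step 9 | (4aS,5S,6R,8aR)-5,8a-dimethyl-5-(4-methylpent-3-en-1-yl)-2-oxooctahydro-2H-chromen-6-yl chloromethanesulfonate | O=C1CC[C@H]2[C@](C)(CCC=C(C)C)[C@H](OS(=O)(=O)CCl)CC[C@@]2(C)O1
F5 | step 12 | (1R,2S,3S,4S)-4-bromo-2-(5-hydroxypent-3-yn-1-yl)-1,3-dimethyl-3-(4-methylpent-3-en-1-yl)cyclohexan-1-ol | OCC#CCC[C@H]1[C@](C)(CCC=C(C)C)[C@@H](Br)CC[C@@]1(C)O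
F6 | step 12 | (1R,2S,3S,4S)-4-bromo-2-[(3Z)-5-hydroxy-3-iodopent-3-en-1-yl]-1,3-dimethyl-3-(4-methylpent-3-en-1-yl)cyclohexan-1-ol | OC/C=C(\I)CC[C@H]1[C@](C)(CCC=C(C)C)[C@@H](Br)CC[C@@]1(C)O
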